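## Retrosynthetic overview

1. Ring A (the carbocycle) is bought rather than built. Phloroglucinol 1 and isobutyryl chloride 2 give phlorisobutyrophenone 3, which accounts for the C–acyl cut.
2. Three C–prenyl cuts follow. 3 and prenyl bromide 4 pass through 5 and 6 to colupulone 7. The third alkylation dearomatises ring A and creates the gem-diprenyl carbon.
3. The last cut is O1–C2 of ring B. The prenyl group on the enol carbon of unprotected 7 is epoxidised enantioselectively to 8. The neighbouring chelated enol oxygen then opens 8 in a 5-exo closure with inversion to give 9.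
4. Ring order: ring A is present from the start and ring B is formed in the final step. That step also sets the only stereocentre under catalyst control, and no protecting groups are used.

Assumption: all dearomatised compounds are rapidly equilibrating enol tautomers. Each is drawn as one tautomer, and 9 is drawn as in the given SMILES. Positions C1–C6 refer to colupulone numbering (C2 acyl, C4 one prenyl, C6 two prenyls).

## Route

Step 1
Reactants: 1 phloroglucinol; 2 isobutyryl chloride
Product: 3 phlorisobutyrophenone
Conditions: AlCl3 (3.5 equiv), CH2Cl2–PhNO2, 0 to 40 °C, 3 h; ice/aq. HCl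
Reagents that add atoms: isobutyryl chloride 2, CC(C)C(=O)Cl
Why: In this Friedel–Crafts C-acylation the AlCl3-bound acylium ion attacks a very electron-rich, threefold-symmetric ring, so only one regioisomer is possible, the chelated aryl ketone formed resists a second acylation, and no stereocentre is formed.

Step 2
Reactants: 3 phlorisobutyrophenone; 4 prenyl bromide (3.1 equiv)
Product: 7 colupulone, via 3-prenylphlorisobutyrophenone 5 (not isolated), via deoxycohumulone 6 (not isolated)
Conditions: KOH (3.3 equiv), degassed H2O, Ar, 0 °C, slow addition of 4, 3 h; aq. HCl; crystallise from hexane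
Reagents that add atoms: prenyl bromide 4, CC(C)=CCBr
Why: This is a threefold C-alkylation of an ambident phloroglucinolate by a soft allylic bromide in water, where the hydrogen-bonded oxygens favour C- over O-attack, the third event is an alkylative dearomatisation at an already prenylated carbon, the sequence stops at 7 because its anion (pKa about 6, all ring carbons substituted) is a poor nucleophile, and the new quaternary carbon carries two identical groups and is not a stereocentre.

Step 3
Reactants: 7 colupulone
Product: 9 (R)-garcinielliptone HC, via colupulone (S)-epoxide 8 (not isolated)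
Conditions: 1,2:4,5-di-O-isopropylidene-β-L-erythro-2,3-hexodiulo-2,6-pyranose (enantiomer of the D-fructose-derived Shi ketone, 30 mol %), KHSO5 (as 2 KHSO5·KHSO4·K2SO4, 1.2–1.5 equiv KHSO5, syringe pump), K2CO3, Bu4NHSO4 (5 mol %), MeCN–CH2(OMe)2/aq. Na2B4O7 buffer with Na2H2(EDTA), pH 10.5, Ar, −5 °C, 1.5 h, stopped at about 70 % conversion (HPLC); work-up at pH 5 (aq. NaH2PO4), extract into CH2Cl2, dry, stir with SiO2, 23 °C, 2–12 h; recover 7
Reagents that add atoms: potassium peroxymonosulfate KHSO5, [K+].[O-]S(=O)(=O)OO (one oxygen atom, relayed through the dioxirane of the ketone catalyst)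
Why: Proposed new method: a Shi asymmetric epoxidation (closest known reaction type: chiral-dioxirane epoxidation of ortho-prenylphenol derivatives followed by 5-exo closure to 2-(2-hydroxypropan-2-yl)dihydrobenzofurans) must here select one of three trisubstituted alkenes in an unprotected β-triketone, which should succeed because the bulky electrophilic dioxirane prefers the C4 prenyl group (allylic carbon on the electron-rich enolate carbon, flat surroundings) over the two C6 prenyl groups (allylic carbon on a neopentyl-like quaternary centre between two carbonyl carbons) and over the shielded tetrasubstituted enolate C=C, the spiro transition state of the L-series ketone gives the (S)-epoxide 8, the carboxylate-like anion of 8 is too weak a nucleophile to open the epoxide at −5 °C, and after acidification the C3–OH (proton already hydrogen-bonded to the acyl C=O as a built-in base, free in-plane lone pair pointing at the side chain) attacks the secondary epoxide carbon in a 5-exo-tet SN2 opening with inversion that sets (R) at C2 of ring B.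

## Compound list

1 | phloroglucinol (benzene-1,3,5-triol) | Oc1cc(O)cc(O)c1 | starting material
2 | isobutyryl chloride (2-methylpropanoyl chloride) | CC(C)C(=O)Cl | starting material
3 | phlorisobutyrophenone, 2-methyl-1-(2,4,6-trihydroxyphenyl)propan-1-one | CC(C)C(=O)c1c(O)cc(O)cc1O | intermediate
4 | prenyl bromide (1-bromo-3-methylbut-2-ene) | CC(C)=CCBr | starting material
5 | 3-prenylphlorisobutyrophenone, 2-methyl-1-[2,4,6-trihydroxy-3-(3-methylbut-2-enyl)phenyl]propan-1-one | CC(C)C(=O)c1c(O)cc(O)c(CC=C(C)C)c1O | intermediate
6 | deoxycohumulone, 2-methyl-1-[2,4,6-trihydroxy-3,5-bis(3-methylbut-2-enyl)phenyl]propan-1-one | CC(C)C(=O)c1c(O)c(CC=C(C)C)c(O)c(CC=C(C)C)c1O | intermediate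
7 | colupulone, 3,5-dihydroxy-2-(2-methylpropanoyl)-4,6,6-tris(3-methylbut-2-enyl)cyclohexa-2,4-dien-1-one (achiral) | CC(C)C(=O)C1=C(O)C(CC=C(C)C)=C(O)C(CC=C(C)C)(CC=C(C)C)C1=O | intermediate
8 | colupulone (S)-epoxide, 4-{[(2S)-3,3-dimethyloxiran-2-yl]methyl}-3,5-dihydroxy-2-(2-methylpropanoyl)-6,6-bis(3-methylbut-2-enyl)cyclohexa-2,4-dien-1-one | CC(C)C(=O)C1=C(O)C(C[C@@H]2OC2(C)C)=C(O)C(CC=C(C)C)(CC=C(C)C)C1=O | intermediate
9 | (R)-garcinielliptone HC, (2R)-7-(1-hydroxy-2-methylpropylidene)-2-(2-hydroxypropan-2-yl)-5,5-bis(3-methylbut-2-enyl)-2,3-dihydro-1-benzofuran-4,6(5H,7H)-dione | CC(C)=CCC1(CC=C(C)C)C(=O)C2=C(O[C@@H](C(C)(C)O)C2)/C(=C(/O)C(C)C)C1=O | target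

## Step count and risks

Total step count: 3. Longest linear sequence: 3.

**Step 3 carries the highest risk.** Four things can go wrong:
- A C6 prenyl group is epoxidised instead, or the product is over-oxidised.
- The enolate is hydroxylated at C4.
- The ring closes through the C5 oxygen (the regioisomeric furan) or 6-endo (the pyran).
- Water opens the tertiary epoxide carbon and the diol then condenses with retention, which would give the (S)-enantiomer. This is why the extract is dried before the SiO2 treatment.

The fallback sets out from 3 and returns at 9. It oxidises before the other two prenyl groups exist and blocks the competing oxygen.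
- 3 is alkylated with one equivalent of 4 (aq. KOH, 0 °C) and 5 is isolated.
- The most acidic, non-chelated hydroxyl of 5 (para to the acyl group) is acylated with pivaloyl chloride/Et3N (CH2Cl2, −20 °C) to give the 4-O-pivalate F3.
- The same L-series ketone/KHSO5/K2CO3 system now meets a single alkene and gives the (S)-epoxide F4.
- The only neighbouring free phenoxide (ortho to the acyl group) opens F4 5-exo with inversion in the basic medium, giving the (R)-dihydrobenzofuran pivalate F5.
- KOH in aqueous MeOH cleaves the ester to the dihydrobenzofurandiol F6.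
- 4 (2.3 equiv) is added to the same flask and alkylates the only free ring carbon twice, through the 5-prenyl compound F7, to give 9.

This takes five steps instead of three. Site selectivity, O-regiochemistry and 5-exo selectivity are then enforced by the structure of the substrate.

**Step 2 is the next risk.** It can give a mixture of di-, tri- and tetraprenylated products and O-prenyl ethers, and 6 and 7 are air-sensitive. The fallback sets out from 3 and returns at 7.
- Only two equivalents of 4 are used and aromatic 6 is isolated.
- The quaternary carbon is made separately by a Tsuji–Trost allylation with prenyl methyl carbonate F2 (from prenol and methyl chloroformate, pyridine) and Pd(PPh3)4 (5 mol %, zerovalent palladium) in THF at 23 °C.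
- Decarboxylation supplies the base. Any O-prenyl ether of this acidic phenol is re-ionised by palladium, so the reaction funnels to the C-alkylated product.
- The soft carbon nucleophile attacks the unsubstituted allyl terminus, which gives the linear prenyl group.

**Step 1 is the lowest risk.** Possible problems are diacylation, O-acylation and tedious removal of PhNO2. The fallback sets out from 1 and returns at 3 and is a Houben–Hoesch reaction. Isobutyronitrile, ZnCl2 and HCl gas in Et2O at 0 °C precipitate the ketiminium chloride F1. F1 cannot react a second time, and boiling water hydrolyses it to 3.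

## Further compounds

F1 | step 1 | 2-methyl-1-(2,4,6-trihydroxyphenyl)propan-1-iminium chloride | CC(C)C(=[NH2+])c1c(O)cc(O)cc1O.[Cl-]
F2 | step 2 | prenyl methyl carbonate (methyl 3-methylbut-2-enyl carbonate) | COC(=O)OCC=C(C)C
F3 | step 3 | 3,5-dihydroxy-4-(2-methylpropanoyl)-2-(3-methylbut-2-enyl)phenyl pivalate | CC(C)C(=O)c1c(O)cc(OC(=O)C(C)(C)C)c(CC=C(C)C)c1O
F4 | step 3 | 2-{[(2S)-3,3-dimethyloxiran-2-yl]methyl}-3,5-dihydroxy-4-(2-methylpropanoyl)phenyl pivalate | CC(C)C(=O)c1c(O)cc(OC(=O)C(C)(C)C)c(C[C@@H]2OC2(C)C)c1O
F5 | step 3 | (2R)-6-hydroxy-2-(2-hydroxypropan-2-yl)-7-(2-methylpropanoyl)-2,3-dihydro-1-benzofuran-4-yl pivalate | CC(C)C(=O)c1c(O)cc(OC(=O)C(C)(C)C)c2C[C@H](C(C)(C)O)Oc12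
F6 | step 3 | 1-[(2R)-4,6-dihydroxy-2-(2-hydroxypropan-2-yl)-2,3-dihydro-1-benzofuran-7-yl]-2-methylpropan-1-one | CC(C)C(=O)c1c(O)cc(O)c2C[C@H](C(C)(C)O)Oc12
F7 | step 3 | 1-[(2R)-4,6-dihydroxy-2-(2-hydroxypropan-2-yl)-5-(3-methylbut-2-enyl)-2,3-dihydro-1-benzofuran-7-yl]-2-methylpropan-1-one | CC(C)C(=O)c1c(O)c(CC=C(C)C)c(O)c2C[C@H](C(C)(C)O)Oc12
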